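**Plan**

1. Retrosynthesis: the three O-benzyl groups come off last. The A–B ester (ring A carbonyl to O4 of ring B) is cut to an aromatic ring A acid and the free 4-hydroxyl of ring B. The B–C ester (ring B carbonyl to the doubly ortho-methylated oxygen of ring C) is cut with ring B in its dihydro, 4,6-dioxocyclohexane form, and every ring is finally opened at C1–C2 and C5–C6.
2. Feature used: rings A, B and C are one unit, a 2,3,5-trimethylbenzoate oxygenated at C4 and C6 with the carboxyl on C1 (ring C has H at C1). In the dihydro form C1, C6 and the carboxyl come from a malonate; C2–C5 and all three methyls come from (E)-4-methylhex-4-en-3-one.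
3. Forward: an aldol condensation gives the enone, and one Michael–Claisen annulation closes the only ring that has to be built; its product supplies all three rings.
4. Ring C is made first (decarboxylation, dehydrogenation, benzylation of the less hindered hydroxyl). Ring B is attached as the saturated β-keto ester by acylketene transfer and then dehydrogenated. Ring A is the same keto ester aromatised, benzylated and saponified; it is joined to O4 of ring B through its mixed trifluoroacetic anhydride, and hydrogenolysis ends the route.
5. Stereochemistry: the target has no stereocentre; the sp3 centres of the saturated rings form as mixtures and are erased on aromatisation.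

Key step: step 2

Remark: the saturated ring intermediates are carried as mixtures of diastereomers and keto–enol tautomers, so their SMILES are written in the keto form without configuration.

**Route**

Step 1
Reactants: 1 pentan-3-one; 2 acetaldehyde
Product: 4 (E)-4-methylhex-4-en-3-one, via aldol adduct 3 (not isolated)
Conditions: 1 (4 equiv), NaOH (cat.), H2O, 0–10 °C, slow addition of 2; then H2SO4 (aq., to pH 1), reflux; distil
Reagents that add atoms: none
Why: Crossed aldol condensation, in which the enolate of the symmetrical ketone (kept in excess) adds to the more electrophilic aldehyde and acid-catalysed dehydration of the β-hydroxy ketone should give the trisubstituted enone as its more stable E isomer; the geometry has no bearing on later steps.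

Step 2
Reactants: 4 (E)-4-methylhex-4-en-3-one; 5 dimethyl malonate
Product: 7 methyl 2,3,5-trimethyl-4,6-dioxocyclohexane-1-carboxylate, via Michael adduct 6 (not isolated)
Conditions: NaOMe (1.1 equiv), MeOH, 0 °C to reflux; then HCl (aq.), 0 °C, pH 2
Reagents that add atoms: none
Why: Methoxide generates the malonate anion, which adds to the β-carbon of enone 4 (Michael addition, new bond C1–C2) to give 6; proton transfer then produces the enolate on the ethyl side of the ketone, which attacks one malonate ester carbonyl and expels methoxide (Claisen/Dieckmann condensation, new bond C5–C6). The closest known reaction is the dimedone-type Michael–Claisen annulation of malonates with enones to cyclohexane-1,3-diones. The single ring closes in a 6-exo-trig mode with the enolate double bond outside the new ring (6-(enolexo)-exo-trig). Four sp3 centres (C1, C2, C3, C5) arise without control as an equilibrating mixture of epimers and enol forms, which is harmless because each becomes sp2 on dehydrogenation. The selectivity needed is Claisen closure through the ethyl-side enolate rather than retro-Michael cleavage or closure from C3; attack from C3 could only give a four-membered ring, and the expelled methoxide deprotonates the strongly acidic 1,3-dione of the product, so the reversible Michael and Claisen equilibria should drain into the sodium dione enolate, from which 7 is released on acidification.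

Step 3
Reactants: 7 methyl 2,3,5-trimethyl-4,6-dioxocyclohexane-1-carboxylate
Product: 9 2,4,5-trimethylcyclohexane-1,3-dione, via keto acid 8 (not isolated)
Conditions: NaOH (2 M aq.), reflux; then HCl (conc.) to pH 1, reflux
Reagents that add atoms: none
Why: Saponification of the β-keto ester followed by decarboxylation of the β-keto acid on acidification and heating, the standard ending of a dimedone-type preparation, should remove the C1 carboxyl and leave the dione that maps onto ring C.

Step 4
Reactants: 9 2,4,5-trimethylcyclohexane-1,3-dione
Product: 10 2,4,5-trimethylbenzene-1,3-diol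
Conditions: Pd/C (10 wt% palladium on carbon, cat.), triglyme, 200 °C, N2 sweep
Reagents that add atoms: none
Why: Catalytic dehydrogenation of a cyclohexane-1,3-dione to the resorcinol over palladium with removal of H2 is an established aromatisation, and the substrate carries no other group that could suffer at this temperature.

Step 5
Reactants: 10 2,4,5-trimethylbenzene-1,3-diol
Product: 11 3-(benzyloxy)-2,5,6-trimethylphenol
Conditions: BnBr (1.0 equiv), K2CO3 (1.0 equiv), acetone, rt to 40 °C
Reagents that add atoms: benzyl bromide, BrCc1ccccc1
Why: In this Williamson ether synthesis with one equivalent of halide the hydroxyl with a free ortho position should be alkylated faster than the one flanked by two methyls (steric control), which leaves the hindered hydroxyl free for acylation.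

Step 6
Reactants: 7 methyl 2,3,5-trimethyl-4,6-dioxocyclohexane-1-carboxylate; 11 3-(benzyloxy)-2,5,6-trimethylphenol
Product: 13 3-(benzyloxy)-2,5,6-trimethylphenyl 2,3,5-trimethyl-4,6-dioxocyclohexane-1-carboxylate, via acylketene 12 (not isolated)
Conditions: 7 (1.5 equiv, added in portions), xylenes, 140 °C, 4 Å MS in a Soxhlet (MeOH removal), N2
Reagents that add atoms: none
Why: Thermal ester exchange of a β-keto ester, in which loss of methanol from the enol of 7 gives the α-oxoketene 12, a small linear electrophile that adds hindered hydroxyl groups through a six-membered pseudopericyclic transition state; removal of methanol should pull the equilibrium to the aryl ester, and any enol ester formed on the dione oxygen is itself a ketene donor and should revert.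

Step 7
Reactants: 13 3-(benzyloxy)-2,5,6-trimethylphenyl 2,3,5-trimethyl-4,6-dioxocyclohexane-1-carboxylate
Product: 14 3-(benzyloxy)-2,5,6-trimethylphenyl 2,4-dihydroxy-3,5,6-trimethylbenzoate
Conditions: DDQ (1.05 equiv), 1,4-dioxane, 60 °C
Reagents that add atoms: none
Why: In this DDQ dehydrogenation, hydride abstraction from the tertiary C2–H of the β-keto ester enol and loss of a proton add the one missing unsaturation, after which enolisation of both ketones gives the aromatic ring B; 60 °C stays below the temperature at which the aryl β-keto ester returns to the ketene, and the benzyl ether is inert to DDQ.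

Step 8
Reactants: 7 methyl 2,3,5-trimethyl-4,6-dioxocyclohexane-1-carboxylate
Product: 15 methyl 2,4-dihydroxy-3,5,6-trimethylbenzoate
Conditions: DDQ (1.05 equiv), 1,4-dioxane, rt to 60 °C
Reagents that add atoms: none
Why: The same DDQ dehydrogenation applied to the parent keto ester should remove the C2 hydride and a proton and, after enolisation, deliver the fully substituted resorcylate that becomes ring A; nothing else in 7 is oxidisable.

Step 9
Reactants: 15 methyl 2,4-dihydroxy-3,5,6-trimethylbenzoate
Product: 16 methyl 2,4-bis(benzyloxy)-3,5,6-trimethylbenzoate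
Conditions: BnBr (3 equiv), K2CO3 (4 equiv), DMF, 80 °C
Reagents that add atoms: benzyl bromide, BrCc1ccccc1
Why: Williamson ether synthesis under forcing conditions, in which excess halide and carbonate in DMF should alkylate both the 4-hydroxyl and the hydrogen-bonded 2-hydroxyl; every ring position is substituted, so C-benzylation cannot divert the phenoxide.

Step 10
Reactants: 16 methyl 2,4-bis(benzyloxy)-3,5,6-trimethylbenzoate
Product: 17 2,4-bis(benzyloxy)-3,5,6-trimethylbenzoic acid
Conditions: KOH (10 equiv), DMSO–H2O (4:1), 90 °C; then HCl (aq.) to pH 2
Reagents that add atoms: potassium hydroxide, [K+].[OH-]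
Why: Saponification with poorly solvated hydroxide in aqueous DMSO is the usual answer to 2,6-disubstituted benzoates that resist aqueous alkali, and the two benzyl ethers are inert to base.

Step 11
Reactants: 17 2,4-bis(benzyloxy)-3,5,6-trimethylbenzoic acid; 14 3-(benzyloxy)-2,5,6-trimethylphenyl 2,4-dihydroxy-3,5,6-trimethylbenzoate
Product: 19 3-(benzyloxy)-2,5,6-trimethylphenyl 4-{[2,4-bis(benzyloxy)-3,5,6-trimethylbenzoyl]oxy}-2-hydroxy-3,5,6-trimethylbenzoate, via mixed anhydride 18 (not isolated)
Conditions: 17 (1.2 equiv), TFAA (1.5 equiv), toluene, rt, 30 min; then 14, rt; NaHCO3 (aq.)–MeOH work-up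
Reagents that add atoms: none
Why: Esterification by the mixed anhydride method, in which TFAA converts 17 into 18 and the electron-rich, doubly ortho-substituted aroyl group is then transferred to the phenol, an established way to join 2,6-disubstituted benzoic acids to hindered phenols; the hydroxyl ortho to the ester of 14 is tied up in a hydrogen bond to the carbonyl and is the poorer nucleophile, so acylation should occur at O4, and any aryl trifluoroacetate is cleaved in the bicarbonate work-up.

Step 12
Reactants: 19 3-(benzyloxy)-2,5,6-trimethylphenyl 4-{[2,4-bis(benzyloxy)-3,5,6-trimethylbenzoyl]oxy}-2-hydroxy-3,5,6-trimethylbenzoate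
Product: 20 thielavin Z8
Conditions: H2 (1 atm), Pd/C (10 wt% palladium on carbon, cat.), EtOAc–THF, rt
Reagents that add atoms: none
Why: Hydrogenolysis of the three aryl benzyl ethers over Pd/C under neutral conditions should free the phenols without touching the two hindered aryl esters.

**Compound list**

1 | pentan-3-one | CCC(=O)CC | starting material
2 | acetaldehyde | CC=O | starting material
3 | 5-hydroxy-4-methylhexan-3-one (aldol adduct, not isolated) | CCC(=O)C(C)C(C)O | intermediate
4 | (E)-4-methylhex-4-en-3-one | CCC(=O)/C(C)=C/C | intermediate
5 | dimethyl malonate | COC(=O)CC(=O)OC | starting material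
6 | dimethyl 2-(3-methyl-4-oxohexan-2-yl)propanedioate (Michael adduct, not isolated) | COC(=O)C(C(=O)OC)C(C)C(C)C(=O)CC | intermediate
7 | methyl 2,3,5-trimethyl-4,6-dioxocyclohexane-1-carboxylate | COC(=O)C1C(C)C(C)C(=O)C(C)C1=O | intermediate
8 | 2,3,5-trimethyl-4,6-dioxocyclohexane-1-carboxylic acid (not isolated) | OC(=O)C1C(C)C(C)C(=O)C(C)C1=O | intermediate
9 | 2,4,5-trimethylcyclohexane-1,3-dione | CC1CC(=O)C(C)C(=O)C1C | intermediate
10 | 2,4,5-trimethylbenzene-1,3-diol | Cc1cc(O)c(C)c(O)c1C | intermediate
11 | 3-(benzyloxy)-2,5,6-trimethylphenol | Cc1cc(OCc2ccccc2)c(C)c(O)c1C | intermediate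
12 | 2,5,6-trimethyl-4-(oxomethylidene)cyclohexane-1,3-dione (acylketene, not isolated) | O=C=C1C(C)C(C)C(=O)C(C)C1=O | intermediate
13 | 3-(benzyloxy)-2,5,6-trimethylphenyl 2,3,5-trimethyl-4,6-dioxocyclohexane-1-carboxylate | CC1C(C)C(=O)C(C)C(=O)C1C(=O)Oc1c(C)c(OCc2ccccc2)cc(C)c1C | intermediate
14 | 3-(benzyloxy)-2,5,6-trimethylphenyl 2,4-dihydroxy-3,5,6-trimethylbenzoate | Cc1c(C)c(O)c(C)c(O)c1C(=O)Oc1c(C)c(OCc2ccccc2)cc(C)c1C | intermediate
15 | methyl 2,4-dihydroxy-3,5,6-trimethylbenzoate | COC(=O)c1c(C)c(C)c(O)c(C)c1O | intermediate
16 | methyl 2,4-bis(benzyloxy)-3,5,6-trimethylbenzoate | COC(=O)c1c(C)c(C)c(OCc2ccccc2)c(C)c1OCc1ccccc1 | intermediate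
17 | 2,4-bis(benzyloxy)-3,5,6-trimethylbenzoic acid | OC(=O)c1c(C)c(C)c(OCc2ccccc2)c(C)c1OCc1ccccc1 | intermediate
18 | 2,4-bis(benzyloxy)-3,5,6-trimethylbenzoic trifluoroacetic anhydride (mixed anhydride, not isolated) | O=C(OC(=O)C(F)(F)F)c1c(C)c(C)c(OCc2ccccc2)c(C)c1OCc1ccccc1 | intermediate
19 | 3-(benzyloxy)-2,5,6-trimethylphenyl 4-{[2,4-bis(benzyloxy)-3,5,6-trimethylbenzoyl]oxy}-2-hydroxy-3,5,6-trimethylbenzoate | Cc1c(C)c(OCc2ccccc2)c(C)c(OCc2ccccc2)c1C(=O)Oc1c(C)c(C)c(C(=O)Oc2c(C)c(OCc3ccccc3)cc(C)c2C)c(O)c1C | intermediate
20 | thielavin Z8, 3-hydroxy-2,5,6-trimethylphenyl 4-[(2,4-dihydroxy-3,5,6-trimethylbenzoyl)oxy]-2-hydroxy-3,5,6-trimethylbenzoate | Cc1cc(O)c(C)c(OC(=O)c2c(C)c(C)c(OC(=O)c3c(C)c(C)c(O)c(C)c3O)c(C)c2O)c1C | target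

**Step count**

Total: 12 steps. Longest linear sequence: 9 steps (steps 1–7, 11 and 12, pentan-3-one to thielavin Z8). The ring A branch (steps 8–10) leaves the main line at compound 7, which also feeds the ring C branch and the acylketene transfer.

**Steps most likely to fail**

Step 6. The doubly ortho-methylated hydroxyl of 11 may add to the ketene more slowly than the ketene dimerises or is captured by the enolised dione of another molecule, and the aryl ester may drift back to the ketene on long heating. The fallback sets out from 15 and 11 and comes back to the route at 14, so it replaces steps 6 and 7 and forms the B–C ester at the aromatic oxidation level. Compound 15 would be allylated at both hydroxyls (allyl bromide, K2CO3, DMF, 60 °C) to methyl 3,5,6-trimethyl-2,4-bis(prop-2-en-1-yloxy)benzoate F1. The hindered methyl ester would be cleaved with KOSiMe3 in THF at reflux, followed by acidification, to 3,5,6-trimethyl-2,4-bis(prop-2-en-1-yloxy)benzoic acid F2. TFAA in toluene would convert F2 into 3,5,6-trimethyl-2,4-bis(prop-2-en-1-yloxy)benzoic trifluoroacetic anhydride F3, which is not isolated and should acylate phenol 11 to 3-(benzyloxy)-2,5,6-trimethylphenyl 3,5,6-trimethyl-2,4-bis(prop-2-en-1-yloxy)benzoate F4. Pd(PPh3)4 with morpholine in THF would then remove both allyl groups and spare the benzyl ether, giving 14.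

Step 11. Discrimination between the two hydroxyls of ring B may be poor, acylation of a hydroxyl flanked by two methyls and deactivated by the para ester may be sluggish, and the acidic medium may strip a benzyl ether from the activated acid. The fallback sets out from 17 and 14 and comes back at 19; it replaces acid-promoted acylation of the neutral phenol by acylation of a selectively formed phenoxide. Acid 17 would be converted with oxalyl chloride and catalytic DMF in CH2Cl2 into 2,4-bis(benzyloxy)-3,5,6-trimethylbenzoyl chloride F5. Compound 14 would be treated with NaH (1.0 equiv) in THF at 0 °C, which should deprotonate the more acidic, non-chelated 4-hydroxyl para to the ester. Addition of F5 (THF, rt to reflux) should then give 19.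

Step 7. DDQ may over-oxidise benzylic positions of the electron-rich rings, hydride abstraction from the hindered tertiary C–H may be slow, and raising the temperature may extrude the ketene from the aryl β-keto ester. The fallback sets out from 13 and comes back at 20; it aromatises by bromination and dehydrobromination and carries a ring C bromide to the end. Bromine (2 equiv) with NaOAc in acetic acid (rt, then 50 °C) should α-brominate the β-dicarbonyl system and, by loss of HBr, aromatise ring B, while the second equivalent brominates the single free position of ring C; the acetate buffer protects the benzyl ether from HBr. The product would be 3-(benzyloxy)-4-bromo-2,5,6-trimethylphenyl 2,4-dihydroxy-3,5,6-trimethylbenzoate F6. Acylation of F6 at O4 with acid 17 under the conditions of step 11 (through mixed anhydride 18) would give 3-(benzyloxy)-4-bromo-2,5,6-trimethylphenyl 4-{[2,4-bis(benzyloxy)-3,5,6-trimethylbenzoyl]oxy}-2-hydroxy-3,5,6-trimethylbenzoate F7. Hydrogenolysis (H2, Pd/C, NaOAc, EtOAc–THF) would remove the aryl bromide together with the three benzyl groups to give 20.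

**Further compounds**

F1 | step 6 | methyl 3,5,6-trimethyl-2,4-bis(prop-2-en-1-yloxy)benzoate | COC(=O)c1c(C)c(C)c(OCC=C)c(C)c1OCC=C
F2 | step 6 | 3,5,6-trimethyl-2,4-bis(prop-2-en-1-yloxy)benzoic acid | OC(=O)c1c(C)c(C)c(OCC=C)c(C)c1OCC=C
F3 | step 6 | 3,5,6-trimethyl-2,4-bis(prop-2-en-1-yloxy)benzoic trifluoroacetic anhydride (formed in the flask) | O=C(OC(=O)C(F)(F)F)c1c(C)c(C)c(OCC=C)c(C)c1OCC=C
F4 | step 6 | 3-(benzyloxy)-2,5,6-trimethylphenyl 3,5,6-trimethyl-2,4-bis(prop-2-en-1-yloxy)benzoate | C=CCOc1c(C)c(C)c(C(=O)Oc2c(C)c(OCc3ccccc3)cc(C)c2C)c(OCC=C)c1C
F5 | step 11 | 2,4-bis(benzyloxy)-3,5,6-trimethylbenzoyl chloride | O=C(Cl)c1c(C)c(C)c(OCc2ccccc2)c(C)c1OCc1ccccc1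
F6 | step 7 | 3-(benzyloxy)-4-bromo-2,5,6-trimethylphenyl 2,4-dihydroxy-3,5,6-trimethylbenzoate | Cc1c(C)c(O)c(C)c(O)c1C(=O)Oc1c(C)c(OCc2ccccc2)c(Br)c(C)c1C
F7 | step 7 | 3-(benzyloxy)-4-bromo-2,5,6-trimethylphenyl 4-{[2,4-bis(benzyloxy)-3,5,6-trimethylbenzoyl]oxy}-2-hydroxy-3,5,6-trimethylbenzoate | Cc1c(C)c(OCc2ccccc2)c(C)c(OCc2ccccc2)c1C(=O)Oc1c(C)c(C)c(C(=O)Oc2c(C)c(OCc3ccccc3)c(Br)c(C)c2C)c(O)c1C
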